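**Retrosynthetic overview**
- The only ring formed is the dihydronaphthalene carbocycle, closed last by an intramolecular Friedel–Crafts alkylation (C1–C8a), which sets C1 trans to the existing C2 centre.
- The C3=C4 enal is disconnected by a crossed aldol condensation between two aldehydes: a C6–C5 aldehyde (pendant ring plus C1, C2, C3, CH2O, CHO) and O-TIPS-vanillin (fused ring plus C4).
- The C6–C5 aldehyde comes from an aryl Grignard addition to a Roche-type aldehyde, followed by alkene cleavage.
- The C2 stereocentre comes from an organocatalytic α-hydroxymethylation of pent-4-enal.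
- Both aromatic rings come from catechol through one shared aryl bromide.

Assumptions: the target is handled as the open γ-hydroxy enal as drawn, not its lactol. The benzylic acetate carbon in 10–12 is carried as an epimeric mixture because it is ionised in step 11. The catalyst sense in step 6 is taken from the standard enamine shielding model, not from a checked literature example.

**Step 1**
Reactants: 1 catechol
Product: 2 guaiacol (2-methoxyphenol)
Conditions: MeI (1.0 equiv), K2CO3, acetone, reflux; distil from veratrole and catechol
Reagents that add atoms: iodomethane, CI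
Why: Williamson mono-O-methylation; statistical, with the by-products separable and recyclable.

**Step 2**
Reactants: 2 guaiacol
Product: 3 4-bromo-2-methoxyphenol
Conditions: NBS, MeCN, 0 °C
Reagents that add atoms: N-bromosuccinimide, O=C1CCC(=O)N1Br
Why: Electrophilic aromatic bromination goes para to the free OH, the stronger director.

**Step 3**
Reactants: 3 4-bromo-2-methoxyphenol
Product: 4 (4-bromo-2-methoxyphenoxy)triisopropylsilane
Conditions: TIPSCl, imidazole, DMF, rt
Reagents that add atoms: TIPSCl, CC(C)[Si](Cl)(C(C)C)C(C)C
Why: Phenol silylation; the aryl TIPS ether tolerates organometallics, amines and TFA and is removed by fluoride at the end.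

**Step 4**
Reactants: 4 aryl bromide
Product: 5 3-methoxy-4-(triisopropylsilyloxy)benzaldehyde (O-TIPS-vanillin)
Conditions: n-BuLi, THF, −78 °C; then DMF, −78 → 0 °C
Reagents that add atoms: DMF, CN(C)C=O
Why: Br–Li exchange and formylation (Bouveault); the anion is para to OTIPS, so no silyl migration.

**Step 5**
Reactants: 6 pent-4-en-1-ol
Product: 7 pent-4-enal
Conditions: (COCl)2, DMSO, Et3N, CH2Cl2, −78 °C; used as a solution
Reagents that add atoms: none
Why: Swern oxidation of a primary alcohol without over-oxidation or alkene migration.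

**Step 6**
Reactants: 7 pent-4-enal
Product: 8 (R)-2-(hydroxymethyl)pent-4-enal
Conditions: 37% aq. HCHO, (S)-α,α-diphenylprolinol TMS ether (10 mol %), pH 7 phosphate buffer, toluene, rt; used crude
Reagents that add atoms: formaldehyde, C=O
Why: Enamine-catalysed asymmetric cross-aldol (α-hydroxymethylation); the (S)-catalyst shields one enamine face, so formaldehyde adds to the other and gives the R centre that becomes C2 of the target.

**Step 7**
Reactants: 8 hydroxy aldehyde
Product: 9 (R)-2-{[(triisopropylsilyl)oxy]methyl}pent-4-enal
Conditions: TIPSCl, imidazole, CH2Cl2, 0 °C → rt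
Reagents that add atoms: TIPSCl, CC(C)[Si](Cl)(C(C)C)C(C)C
Why: Primary-OH silylation converts the dehydration-prone β-hydroxy aldehyde into a Roche-type aldehyde; mild base and low temperature keep the α-centre intact.

**Step 8**
Reactants: 4 aryl bromide (as its Grignard reagent); 9 aldehyde
Product: 10 (1RS,2R)-1-[3-methoxy-4-(triisopropylsilyloxy)phenyl]-2-{[(triisopropylsilyl)oxy]methyl}pent-4-en-1-yl acetate
Conditions: Mg, THF, 40 °C; then 9, −78 → −20 °C; then Ac2O, DMAP (cat.), → rt
Reagents that add atoms: acetic anhydride, CC(=O)OC(C)=O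
Why: Grignard addition to the α-branched aldehyde outruns enolisation, so the 2R centre is kept; the new carbinol forms as an inconsequential mixture and is trapped in situ as a benzylic acetate.

**Step 9**
Reactants: 10 alkene
Product: 11 (3R,4RS)-4-acetoxy-4-[3-methoxy-4-(triisopropylsilyloxy)phenyl]-3-{[(triisopropylsilyl)oxy]methyl}butanal
Conditions: OsO4 (cat.), NaIO4, 2,6-lutidine, dioxane/H2O, rt
Reagents that add atoms: NaIO4, [Na+].[O-]I(=O)(=O)=O, with cat. OsO4, O=[Os](=O)(=O)=O (source of the aldehyde oxygen)
Why: Lemieux–Johnson cleavage of the terminal alkene; it spares the electron-rich arene, the acetate and the silyl ethers, and the new aldehyde has only an α-CH2, so nothing can epimerise.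

**Step 10**
Reactants: 11 aldehyde; 5 O-TIPS-vanillin (1.5 equiv)
Product: 12 (2E)-2-[(1RS,2R)-1-acetoxy-1-{3-methoxy-4-(triisopropylsilyloxy)phenyl}-3-(triisopropylsilyloxy)propan-2-yl]-3-[3-methoxy-4-(triisopropylsilyloxy)phenyl]prop-2-enal
Conditions: pyrrolidine (20 mol %), 4-(dimethylamino)benzoic acid (20 mol %), CH2Cl2, 4 Å MS, rt → 40 °C
Reagents that add atoms: none
Why: Amine/acid-catalysed crossed aldol condensation (enamine of 11 plus iminium of non-enolisable 5, Mannich-type, then elimination) gives the thermodynamic E-enal, which places the vanillyl ring cis to the stereocentre-bearing carbon as the ring closure needs.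

**Step 11**
Reactants: 12 enal
Product: 13 (3R,4S)-7-methoxy-4-[3-methoxy-4-(triisopropylsilyloxy)phenyl]-6-(triisopropylsilyloxy)-3-{[(triisopropylsilyl)oxy]methyl}-3,4-dihydronaphthalene-2-carbaldehyde
Conditions: TFA, CH2Cl2, −20 → 0 °C
Reagents that add atoms: none
Why: Acid ionises the p-silyloxybenzylic acetate and the cation is trapped in a 6-membered intramolecular Friedel–Crafts alkylation at the position para to OMe; the aryl group adds anti to the neighbouring CH2OTIPS (also the thermodynamic trans-diaxial product), so the 3R centre sets C4 as S.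

**Step 12**
Reactants: 13 tris-silyl ether
Product: 14 (3R,4S)-6-hydroxy-4-(4-hydroxy-3-methoxyphenyl)-3-(hydroxymethyl)-7-methoxy-3,4-dihydronaphthalene-2-carbaldehyde
Conditions: TBAF, AcOH, THF, 0 °C → rt, under Ar
Reagents that add atoms: none
Why: Buffered fluoride removes the two aryl and one alkyl TIPS ethers without touching the enal or the non-acidic C3/C4 stereocentres; argon avoids oxidative aromatisation of the phenolic dihydronaphthalene.

**Compound list**
1 | catechol | Oc1ccccc1O | starting material
2 | guaiacol | COc1ccccc1O | intermediate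
3 | 4-bromo-2-methoxyphenol | COc1cc(Br)ccc1O | intermediate
4 | (4-bromo-2-methoxyphenoxy)triisopropylsilane | COc1cc(Br)ccc1O[Si](C(C)C)(C(C)C)C(C)C | intermediate
5 | 3-methoxy-4-(triisopropylsilyloxy)benzaldehyde | COc1cc(C=O)ccc1O[Si](C(C)C)(C(C)C)C(C)C | intermediate
6 | pent-4-en-1-ol | C=CCCCO | starting material
7 | pent-4-enal | C=CCCC=O | intermediate
8 | (R)-2-(hydroxymethyl)pent-4-enal | O=C[C@@H](CO)CC=C | intermediate
9 | (R)-2-{[(triisopropylsilyl)oxy]methyl}pent-4-enal | O=C[C@@H](CO[Si](C(C)C)(C(C)C)C(C)C)CC=C | intermediate
10 | (1RS,2R)-1-aryl-2-(TIPSOCH2)pent-4-en-1-yl acetate (aryl = 3-MeO-4-TIPSO-phenyl) | CC(=O)OC(c1ccc(O[Si](C(C)C)(C(C)C)C(C)C)c(OC)c1)[C@@H](CO[Si](C(C)C)(C(C)C)C(C)C)CC=C | intermediate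
11 | (3R,4RS)-4-acetoxy-4-aryl-3-(TIPSOCH2)butanal | CC(=O)OC(c1ccc(O[Si](C(C)C)(C(C)C)C(C)C)c(OC)c1)[C@@H](CO[Si](C(C)C)(C(C)C)C(C)C)CC=O | intermediate
12 | (2E)-enal from the crossed aldol condensation (2R at the branching carbon, acetate carbon RS) | CC(=O)OC(c1ccc(O[Si](C(C)C)(C(C)C)C(C)C)c(OC)c1)[C@@H](CO[Si](C(C)C)(C(C)C)C(C)C)/C(C=O)=C\c1ccc(O[Si](C(C)C)(C(C)C)C(C)C)c(OC)c1 | intermediate
13 | (3R,4S)-tris-TIPS dihydronaphthalene-2-carbaldehyde | COc1cc([C@H]2c3cc(O[Si](C(C)C)(C(C)C)C(C)C)c(OC)cc3C=C(C=O)[C@@H]2CO[Si](C(C)C)(C(C)C)C(C)C)ccc1O[Si](C(C)C)(C(C)C)C(C)C | intermediate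
14 | (3R,4S)-6-hydroxy-4-(4-hydroxy-3-methoxyphenyl)-3-(hydroxymethyl)-7-methoxy-3,4-dihydronaphthalene-2-carbaldehyde | COc1cc([C@H]2c3cc(O)c(OC)cc3C=C(C=O)[C@@H]2CO)ccc1O | target

**Step count**
- Total steps: 12.
- Longest linear sequence: 8 steps (1→2→3→4→10→11→12→13→14 via steps 1, 2, 3, 8, 9, 10, 11, 12; the branch from 6 via steps 5, 6, 7, 8–12 is also 8).

**Steps most likely to fail**
1. Steps 6–7 (hydroxymethylation and silylation). The β-hydroxy aldehyde can dimerise, dehydrate or lose ee. Fallback: set the centre by enzymatic desymmetrisation instead. Make prochiral 2-allylpropane-1,3-diol (malonate allylation, then LiAlH4), form the monoacetate with a lipase and vinyl acetate, then choose the order of TIPS protection, deacetylation and oxidation so that 9 is obtained.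
2. Step 10 (crossed aldol condensation). The electron-rich aldehyde 5 may react slowly, allowing self-condensation of 11. Fallback: couple at the ester oxidation level. Oxidise 11 to its methyl ester (Pinnick, then methylation), run a LiHMDS aldol with 5, eliminate with MsCl/DBU to the E-cinnamate, cyclise as in step 11, then use DIBAL followed by MnO2 (selective for the allylic alcohol) to restore the enal.
3. Step 11 (Friedel–Crafts closure). The attacking ring is deactivated by the enal, so E1 loss of the adjacent H, O-trapping by the aldehyde, or conjugate attack by the pendant ring may compete. Fallback: reverse the order of bond formation. Set the diaryl methine first by Rh/chiral-diene asymmetric 1,4-addition of the pendant arylboronic acid (from 4) to an ortho-(dioxolanyl)cinnamate made from a 6-bromovanillin derivative, add the two-carbon unit by enolate allylation, and close the ring last by intramolecular aldol condensation (C3=C4).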